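**Retrosynthetic overview**

1. Late stage: the ester comes from icosanoyl chloride; C12–C13 is made by a B-alkyl Suzuki coupling of iodide 21 with the (Z)-vinyl iodide 25, which already carries the C13=C14 geometry (from but-2-yne-1,4-diol).
2. Ring B decoration: the C8 methyl comes from methylenation and diimide reduction; the quaternary C9 comes from two α′-alkylations of enone 13, whose C6=C7 bond blocks C7.
3. Ring A (second ring formed): a [3+3] Michael–Wittig annulation of enone 6 with allylidenetriphenylphosphorane forms C1–C10 and C3=C4 in one operation.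
4. Enabling feature: in ring B of 6 the enone β-carbon C10 and the acetyl carbonyl carbon C4 both sit on quaternary C5. This 1,3-dielectrophile matches the 1,3-dinucleophilic C1–C3 ylide.
5. Ring B (first ring formed) and the C5 stereocenter come from an enantioselective Diels–Alder reaction of diene 1 with methacrolein 2.

Key step: step 3

Remark: carbons are labelled C1–C20 as in the clerodane skeleton (ring A = C1–C5 and C10, ring B = C5–C10, side chain C11–C16); icosanoyl chloride is taken as the commercial source of the acyl group.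

**Route**

Step 1
Reactants: 1 (E)-1-(dimethylamino)-3-[(tert-butyldimethylsilyl)oxy]buta-1,3-diene; 2 methacrolein
Product: 5 (4R)-4-(1-hydroxyethyl)-4-methylcyclohex-2-en-1-one, via Diels–Alder adduct 3 (not isolated), via magnesium alkoxide 4 (not isolated)
Conditions: 1-naphthyl-TADDOL (20 mol %, the enantiomer that gives 1R), toluene, −80 °C; MeMgBr, Et2O, −78 °C; 2 M HCl, THF, 0 °C → rt
Reagents that add atoms: methylmagnesium bromide, C[Mg]Br
Why: Hydrogen-bond-catalysed Diels–Alder reaction of an electron-rich 1-amino-3-siloxydiene with an α-substituted acrolein, in which the TADDOL shields one face of the bound aldehyde and so sets the quaternary carbon (the later C5) while the ortho/para rule fixes the regiochemistry; Grignard addition to the aldehyde and acid-induced desilylation with β-elimination of dimethylamine then unmask the enone in the same flask.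

Step 2
Reactants: 5 (4R)-4-(1-hydroxyethyl)-4-methylcyclohex-2-en-1-one
Product: 6 (4R)-4-acetyl-4-methylcyclohex-2-en-1-one
Conditions: Dess–Martin periodinane, NaHCO3, CH2Cl2, rt
Reagents that add atoms: none
Why: Dess–Martin oxidation of a secondary alcohol, which merges both carbinol epimers into one methyl ketone and cannot touch the quaternary stereocenter.

Step 3
Reactants: 6 (4R)-4-acetyl-4-methylcyclohex-2-en-1-one; 7 allyltriphenylphosphonium bromide
Product: 10 (4aR,8aS)-4a,5-dimethyl-3,4,4a,8a-tetrahydronaphthalen-2(1H)-one, via allylidenetriphenylphosphorane 8 (not isolated), via ketone ylide 9 (not isolated)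
Conditions: 7, KN(SiMe3)2, THF, −78 °C; then 6, −78 → 65 °C
Reagents that add atoms: none
Why: Proposed new method: ylide 8 should add through its γ-carbon to C10, the β-carbon of the ring-B enone (1,4-addition); the enolate then takes a proton from C1 to give ketone ylide 9, whose α-carbon (C3) attacks the C4 acetyl carbonyl, and the oxaphosphetane collapses to C3=C4 and Ph3PO. The closest known reaction type is the [3+3] Michael–Wittig cyclohexadiene synthesis from allylidenephosphoranes and enones or alkylidene β-dicarbonyl compounds; here the Wittig acceptor is moved from the enone carbonyl to the acetyl group on the γ-carbon C5. Ring A closes by an intramolecular Wittig reaction, a 6-exo-trig attack on the exocyclic C4=O; closure onto C8=O is excluded because it would need a bridgehead (anti-Bredt) alkene in a bicyclo[3.3.1] frame. C10 is the only new stereocenter and is controlled by quaternary C5: the ylide should enter anti to the acetyl group, which prefers the pseudoaxial position (smaller A value than methyl) and is the better σ-acceptor (Felkin–Anh-type alignment), so C1 and C4 end up trans and the ring fusion is trans. The step needs γ-1,4-attack rather than α-1,2-attack, and olefination of C4 rather than C8; the soft delocalised lithium-free ylide, the neopentyl position of the acetyl group and the Bredt constraint should secure this. The extra C1=C2 bond is the price of the allyl reagent and is removed in step 4.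

Step 4
Reactants: 10 (4aR,8aS)-4a,5-dimethyl-3,4,4a,8a-tetrahydronaphthalen-2(1H)-one
Product: 11 (4aR,8aR)-4a,5-dimethyl-3,4,4a,7,8,8a-hexahydronaphthalen-2(1H)-one
Conditions: KO2CN=NCO2K, AcOH, MeOH/pyridine, 0 °C → rt
Reagents that add atoms: none
Why: Diimide reduction (concerted syn transfer of H2), which is far faster at the cis-disubstituted C1=C2 bond of the diene than at the trisubstituted C3=C4 bond shielded by quaternary C5 and leaves the ketone alone.

Step 5
Reactants: 11 (4aR,8aR)-4a,5-dimethyl-3,4,4a,7,8,8a-hexahydronaphthalen-2(1H)-one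
Product: 13 (4aS,8aR)-4a,5-dimethyl-4a,7,8,8a-tetrahydronaphthalen-2(1H)-one, via lithium enolate 12 (not isolated)
Conditions: LiN(i-Pr)2, THF, −78 °C; PhS(Cl)=N-t-Bu, −78 °C
Reagents that add atoms: none
Why: Kinetic enolisation of this trans-2-decalone-type ketone should occur at C7, away from the ring fusion, and oxidation of the enolate with the sulfinimidoyl chloride (a one-pot ketone dehydrogenation) then gives the C6=C7 enone, which blocks C7 during the two alkylations that follow.

Step 6
Reactants: 13 (4aS,8aR)-4a,5-dimethyl-4a,7,8,8a-tetrahydronaphthalen-2(1H)-one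
Product: 15 (4aR,8aR)-1,4a,5-trimethyl-4a,7,8,8a-tetrahydronaphthalen-2(1H)-one (C1 epimers), via lithium dienolate 14 (not isolated)
Conditions: LiN(i-Pr)2, THF, −78 °C; MeI, −78 → 0 °C
Reagents that add atoms: iodomethane, CI
Why: Kinetic α′-alkylation of an enone: with no γ-hydrogen (C5 is quaternary) the amide base can only deprotonate C9, and the configuration created at C9 is irrelevant because the centre is enolised again in step 7.

Step 7
Reactants: 15 (4aR,8aR)-1,4a,5-trimethyl-4a,7,8,8a-tetrahydronaphthalen-2(1H)-one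
Product: 17 methyl 2-[(1R,4aR,8aS)-1,4a,5-trimethyl-2-oxo-1,2,4a,7,8,8a-hexahydronaphthalen-1-yl]acetate, via lithium dienolate 16 (not isolated)
Conditions: LiN(i-Pr)2, THF/DMPU, −78 °C; BrCH2CO2Me, −78 → 0 °C
Reagents that add atoms: methyl bromoacetate, COC(=O)CBr
Why: Alkylation of the fully substituted α′-enolate, in which the electrophile should enter on the face opposite to the axial C5 methyl group and to C1, so that the CH2CO2Me group becomes equatorial and the C9 methyl axial, the outcome known for alkylations of related angularly methylated octalone enolates.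

Step 8
Reactants: 17 methyl 2-[(1R,4aR,8aS)-1,4a,5-trimethyl-2-oxo-1,2,4a,7,8,8a-hexahydronaphthalen-1-yl]acetate
Product: 18 methyl 2-[(1R,4aR,8aR)-1,4a,5-trimethyl-2-methylidene-1,2,4a,7,8,8a-hexahydronaphthalen-1-yl]acetate
Conditions: Zn, CH2Br2, TiCl4, THF/CH2Cl2, 0 °C → rt
Reagents that add atoms: dibromomethane, BrCBr
Why: Lombardo–Takai methylenation, a non-basic gem-dimetallic olefination that converts the hindered, non-enolisable ketone into the exocyclic methylene group without touching the ester.

Step 9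
Reactants: 18 methyl 2-[(1R,4aR,8aR)-1,4a,5-trimethyl-2-methylidene-1,2,4a,7,8,8a-hexahydronaphthalen-1-yl]acetate
Product: 19 methyl 2-[(1S,2R,4aR,8aR)-1,2,4a,5-tetramethyl-1,2,3,4,4a,7,8,8a-octahydronaphthalen-1-yl]acetate
Conditions: KO2CN=NCO2K (excess, in portions), AcOH, MeOH/pyridine, rt
Reagents that add atoms: none
Why: Diimide reduction of the cis-disubstituted C6=C7 bond and the 1,1-disubstituted exocyclic bond, with syn delivery of hydrogen to C8 from the face opposite to the two axial methyl groups on C5 and C9 so that the new methyl group is equatorial (8R), while the trisubstituted C3=C4 bond reacts much more slowly.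

Step 10
Reactants: 19 methyl 2-[(1S,2R,4aR,8aR)-1,2,4a,5-tetramethyl-1,2,3,4,4a,7,8,8a-octahydronaphthalen-1-yl]acetate
Product: 20 2-[(1S,2R,4aR,8aR)-1,2,4a,5-tetramethyl-1,2,3,4,4a,7,8,8a-octahydronaphthalen-1-yl]ethan-1-ol
Conditions: LiAlH4, THF, 0 °C
Reagents that add atoms: none
Why: Hydride reduction of the ester to the primary alcohol by LiAlH4, which leaves the isolated trisubstituted alkene untouched.

Step 11
Reactants: 20 2-[(1S,2R,4aR,8aR)-1,2,4a,5-tetramethyl-1,2,3,4,4a,7,8,8a-octahydronaphthalen-1-yl]ethan-1-ol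
Product: 21 (1S,2R,4aR,8aR)-1-(2-iodoethyl)-1,2,4a,5-tetramethyl-1,2,3,4,4a,7,8,8a-octahydronaphthalene
Conditions: I2, PPh3, imidazole, CH2Cl2, 0 °C → rt
Reagents that add atoms: iodine, II
Why: Appel-type iodination, an SN2 displacement of the activated primary alkoxyphosphonium by iodide at a carbon that is not neopentyl.

Step 12
Reactants: 22 but-2-yne-1,4-diol
Product: 23 4-[(tert-butyldimethylsilyl)oxy]but-2-yn-1-ol
Conditions: 22 (4 equiv), t-BuMe2SiCl, imidazole, THF/DMF, 0 °C
Reagents that add atoms: tert-butyldimethylsilyl chloride, CC(C)(C)[Si](C)(C)Cl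
Why: Statistical monosilylation of the symmetric diol used in excess, the surplus diol being removed by aqueous extraction.

Step 13
Reactants: 23 4-[(tert-butyldimethylsilyl)oxy]but-2-yn-1-ol
Product: 25 (2Z)-4-[(tert-butyldimethylsilyl)oxy]-3-iodobut-2-en-1-ol, via sodium alkenylalanate 24 (not isolated)
Conditions: NaAlH2(OCH2CH2OMe)2, THF, 0 °C → rt; EtOAc; I2, −78 → 0 °C
Reagents that add atoms: iodine, II
Why: Alkoxide-directed trans-hydroalumination of the propargylic alcohol places aluminium on the distal alkyne carbon cis to the CH2O group, and iodinolysis with retention gives the Z-vinyl iodide in which the future C15 and C16 are already trans.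

Step 14
Reactants: 21 (1S,2R,4aR,8aR)-1-(2-iodoethyl)-1,2,4a,5-tetramethyl-1,2,3,4,4a,7,8,8a-octahydronaphthalene; 25 (2Z)-4-[(tert-butyldimethylsilyl)oxy]-3-iodobut-2-en-1-ol
Product: 28 (2E)-3-{[(tert-butyldimethylsilyl)oxy]methyl}-5-[(1S,2R,4aR,8aR)-1,2,4a,5-tetramethyl-1,2,3,4,4a,7,8,8a-octahydronaphthalen-1-yl]pent-2-en-1-ol, via alkyllithium 26 (not isolated), via lithium borinate 27 (not isolated)
Conditions: 21, t-BuLi (2.1 equiv), Et2O, −78 °C; B-methoxy-9-BBN, THF, −78 °C → rt; then 25, Pd(dppf)Cl2 (5 mol %), K3PO4 (aq), DMF, rt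
Reagents that add atoms: none
Why: B-alkyl Suzuki–Miyaura coupling after iodine–lithium exchange and capture by B-methoxy-9-BBN, which joins C12 to C13 with retention of the alkene geometry and tolerates the free hydroxyl group.

Step 15
Reactants: 28 (2E)-3-{[(tert-butyldimethylsilyl)oxy]methyl}-5-[(1S,2R,4aR,8aR)-1,2,4a,5-tetramethyl-1,2,3,4,4a,7,8,8a-octahydronaphthalen-1-yl]pent-2-en-1-ol; 29 icosanoyl chloride
Product: 30 (2E)-3-{[(tert-butyldimethylsilyl)oxy]methyl}-5-[(1S,2R,4aR,8aR)-1,2,4a,5-tetramethyl-1,2,3,4,4a,7,8,8a-octahydronaphthalen-1-yl]pent-2-en-1-yl icosanoate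
Conditions: pyridine, DMAP (cat.), CH2Cl2, 0 °C → rt
Reagents that add atoms: none
Why: DMAP-catalysed acylation of the only free (primary allylic) hydroxyl group with the acid chloride.

Step 16
Reactants: 30 (2E)-3-{[(tert-butyldimethylsilyl)oxy]methyl}-5-[(1S,2R,4aR,8aR)-1,2,4a,5-tetramethyl-1,2,3,4,4a,7,8,8a-octahydronaphthalen-1-yl]pent-2-en-1-yl icosanoate
Product: 31 (2E)-3-(hydroxymethyl)-5-[(1S,2R,4aR,8aR)-1,2,4a,5-tetramethyl-1,2,3,4,4a,7,8,8a-octahydronaphthalen-1-yl]pent-2-en-1-yl icosanoate (CNP0168335.1)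
Conditions: HF·pyridine, THF/pyridine, 0 °C → rt
Reagents that add atoms: none
Why: Fluoride-mediated cleavage of the primary silyl ether under buffered conditions that spare the ester, acyl migration being impossible because the two CH2O groups are trans across the C13=C14 bond.

**Compound list**

1 | (E)-1-(dimethylamino)-3-[(tert-butyldimethylsilyl)oxy]buta-1,3-diene | CN(C)/C=C/C(=C)O[Si](C)(C)C(C)(C)C | starting material
2 | methacrolein (2-methylprop-2-enal) | CC(=C)C=O | starting material
3 | (1R)-4-[(tert-butyldimethylsilyl)oxy]-2-(dimethylamino)-1-methylcyclohex-3-ene-1-carbaldehyde (Diels–Alder adduct, C2 epimers) | CC(C)(C)[Si](C)(C)OC1=CC(N(C)C)[C@](C)(C=O)CC1 | intermediate (not isolated)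
4 | bromomagnesium alkoxide of the methyl carbinol formed from 3 (carbinol epimers) | CC(C)(C)[Si](C)(C)OC1=CC(N(C)C)[C@](C)(C(C)O[Mg]Br)CC1 | intermediate (not isolated)
5 | (4R)-4-(1-hydroxyethyl)-4-methylcyclohex-2-en-1-one (carbinol epimers) | O=C1CC[C@@](C)(C(C)O)C=C1 | intermediate
6 | (4R)-4-acetyl-4-methylcyclohex-2-en-1-one | O=C1CC[C@@](C)(C(C)=O)C=C1 | intermediate
7 | allyltriphenylphosphonium bromide | C=CC[P+](c1ccccc1)(c1ccccc1)c1ccccc1.[Br-] | starting material
8 | allylidenetriphenylphosphorane | C=CC=P(c1ccccc1)(c1ccccc1)c1ccccc1 | intermediate (not isolated)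
9 | (3S,4R)-4-acetyl-4-methyl-3-[3-(triphenyl-λ5-phosphanylidene)prop-1-en-1-yl]cyclohexan-1-one (ketone ylide, side chain trans to acetyl) | O=C1CC[C@@](C)(C(C)=O)[C@H](C=CC=P(c2ccccc2)(c2ccccc2)c2ccccc2)C1 | intermediate (not isolated)
10 | (4aR,8aS)-4a,5-dimethyl-3,4,4a,8a-tetrahydronaphthalen-2(1H)-one (trans-fused) | O=C1CC[C@@]2(C)C(C)=CC=C[C@@H]2C1 | intermediate
11 | (4aR,8aR)-4a,5-dimethyl-3,4,4a,7,8,8a-hexahydronaphthalen-2(1H)-one | O=C1CC[C@@]2(C)C(C)=CCC[C@@H]2C1 | intermediate
12 | lithium enolate of 11 (C8–OLi, C7=C8) | [Li]OC1=CC[C@@]2(C)C(C)=CCC[C@@H]2C1 | intermediate (not isolated)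
13 | (4aS,8aR)-4a,5-dimethyl-4a,7,8,8a-tetrahydronaphthalen-2(1H)-one | O=C1C=C[C@@]2(C)C(C)=CCC[C@@H]2C1 | intermediate
14 | lithium cross-conjugated dienolate of 13 (C8–OLi, C8=C9) | [Li]OC1C=C[C@@]2(C)C(C)=CCC[C@@H]2C=1 | intermediate (not isolated)
15 | (4aR,8aR)-1,4a,5-trimethyl-4a,7,8,8a-tetrahydronaphthalen-2(1H)-one (C1 epimers) | O=C1C=C[C@@]2(C)C(C)=CCC[C@@H]2C1C | intermediate
16 | lithium dienolate of 15 (C8–OLi, tetrasubstituted C8=C9) | [Li]OC1C=C[C@@]2(C)C(C)=CCC[C@@H]2C=1C | intermediate (not isolated)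
17 | methyl 2-[(1R,4aR,8aS)-1,4a,5-trimethyl-2-oxo-1,2,4a,7,8,8a-hexahydronaphthalen-1-yl]acetate | COC(=O)C[C@@]1(C)C(=O)C=C[C@@]2(C)C(C)=CCC[C@H]12 | intermediate
18 | methyl 2-[(1R,4aR,8aR)-1,4a,5-trimethyl-2-methylidene-1,2,4a,7,8,8a-hexahydronaphthalen-1-yl]acetate | COC(=O)C[C@@]1(C)C(=C)C=C[C@@]2(C)C(C)=CCC[C@H]12 | intermediate
19 | methyl 2-[(1S,2R,4aR,8aR)-1,2,4a,5-tetramethyl-1,2,3,4,4a,7,8,8a-octahydronaphthalen-1-yl]acetate | COC(=O)C[C@@]1(C)[C@H](C)CC[C@@]2(C)C(C)=CCC[C@H]12 | intermediate
20 | 2-[(1S,2R,4aR,8aR)-1,2,4a,5-tetramethyl-1,2,3,4,4a,7,8,8a-octahydronaphthalen-1-yl]ethan-1-ol | OCC[C@@]1(C)[C@H](C)CC[C@@]2(C)C(C)=CCC[C@H]12 | intermediate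
21 | (1S,2R,4aR,8aR)-1-(2-iodoethyl)-1,2,4a,5-tetramethyl-1,2,3,4,4a,7,8,8a-octahydronaphthalene | ICC[C@@]1(C)[C@H](C)CC[C@@]2(C)C(C)=CCC[C@H]12 | intermediate
22 | but-2-yne-1,4-diol | OCC#CCO | starting material
23 | 4-[(tert-butyldimethylsilyl)oxy]but-2-yn-1-ol | CC(C)(C)[Si](C)(C)OCC#CCO | intermediate
24 | sodium alkenylalanate (five-membered cyclic alkoxy(alkenyl)bis(2-methoxyethoxy)aluminate from 23) | [Na+].COCCO[Al-]1(OCCOC)OCC=C1CO[Si](C)(C)C(C)(C)C | intermediate (not isolated)
25 | (2Z)-4-[(tert-butyldimethylsilyl)oxy]-3-iodobut-2-en-1-ol | OC/C=C(/CO[Si](C)(C)C(C)(C)C)I | intermediate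
26 | alkyllithium from 21 (C12–Li) | [Li]CC[C@@]1(C)[C@H](C)CC[C@@]2(C)C(C)=CCC[C@H]12 | intermediate (not isolated)
27 | lithium B-alkyl-B-methoxy-9-borabicyclo[3.3.1]nonane borinate from 26 | [Li+].CO[B-]1(CC[C@@]3(C)[C@H](C)CC[C@@]4(C)C(C)=CCC[C@H]34)C2CCCC1CCC2 | intermediate (not isolated)
28 | (2E)-3-{[(tert-butyldimethylsilyl)oxy]methyl}-5-[(1S,2R,4aR,8aR)-1,2,4a,5-tetramethyl-1,2,3,4,4a,7,8,8a-octahydronaphthalen-1-yl]pent-2-en-1-ol | OC/C=C(/CO[Si](C)(C)C(C)(C)C)CC[C@@]1(C)[C@H](C)CC[C@@]2(C)C(C)=CCC[C@H]12 | intermediate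
29 | icosanoyl chloride | CCCCCCCCCCCCCCCCCCCC(=O)Cl | starting material
30 | (2E)-3-{[(tert-butyldimethylsilyl)oxy]methyl}-5-[(1S,2R,4aR,8aR)-1,2,4a,5-tetramethyl-1,2,3,4,4a,7,8,8a-octahydronaphthalen-1-yl]pent-2-en-1-yl icosanoate | CCCCCCCCCCCCCCCCCCCC(=O)OC/C=C(/CO[Si](C)(C)C(C)(C)C)CC[C@@]1(C)[C@H](C)CC[C@@]2(C)C(C)=CCC[C@H]12 | intermediate
31 | (2E)-3-(hydroxymethyl)-5-[(1S,2R,4aR,8aR)-1,2,4a,5-tetramethyl-1,2,3,4,4a,7,8,8a-octahydronaphthalen-1-yl]pent-2-en-1-yl icosanoate (CNP0168335.1) | CCCCCCCCCCCCCCCCCCCC(=O)OC/C=C(/CO)CC[C@@]1(C)[C@H](C)CC[C@@]2(C)C(C)=CCC[C@H]12 | target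

**Step count and risks**

Total: 16 steps. Longest linear sequence: 14 steps (steps 1–11 and 14–16).

Step 3 (proposed new method). What may go wrong: α-1,2-attack of the ylide, that is direct Wittig olefination of C4=O (or C8=O), may outrun the γ-1,4-addition to the hindered C10, so that ring A never closes. The fallback uses known chemistry, sets out from 6 and comes back at 11, so that step 4 is skipped. Copper-catalysed conjugate addition of but-3-enylmagnesium bromide in the presence of Me3SiCl (CuBr·SMe2 cat., THF, −78 °C) should give the silyl enol ether F1. Wittig methylenation of its acetyl group (Ph3P=CH2, THF) should give the isopropenyl triene F2. Ring-closing metathesis (second-generation Hoveyda–Grubbs catalyst, CH2Cl2, 40 °C) should form the trisubstituted C3=C4 bond of the bicyclic silyl enol ether F3, and dilute HCl then releases ketone 11.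

Step 9. What may go wrong: loss of chemoselectivity, because diimide has to reduce two hindered double bonds next to quaternary C5 and C9 and may start on C3=C4 before they are consumed. The fallback sets out from 17 and comes back at 19, reducing each bond with its own selective reagent. Conjugate reduction of the enone with [(Ph3P)CuH]6 (benzene, rt) should give the saturated keto ester F4. Methylenation as in step 8 (Zn, CH2Br2, TiCl4) should give the methylidene ester F5. Homogeneous hydrogenation of its single 1,1-disubstituted alkene (H2, RhCl(PPh3)3, benzene) should give 19 and leave the trisubstituted alkene alone.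

Step 1. What may go wrong: insufficient enantiofacial discrimination of methacrolein by the hydrogen-bonding catalyst, which is the only source of absolute configuration. The fallback sets out from commercial acetophenone and comes back at 6, using dearomatisation and a biocatalytic desymmetrisation. Birch reductive methylation (K, NH3, t-BuOH, THF, −78 °C; LiBr; MeI) should give 1-acetyl-1-methylcyclohexa-2,5-diene F6. Allylic oxidation of its doubly allylic CH2 group (CrO3, 3,5-dimethylpyrazole, CH2Cl2, −20 °C) should give the prochiral dienone F7, which is used at once. An ene-reductase (flavin-dependent, NADPH recycled with glucose dehydrogenase and glucose, selected by screening for the R product) should reduce one of the two enantiotopic C=C bonds to give 6.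

Further compounds
F1 | step 3 | {[(3R,4R)-4-acetyl-3-(but-3-en-1-yl)-4-methylcyclohex-1-en-1-yl]oxy}trimethylsilane | C[Si](C)(C)OC1=C[C@@H](CCC=C)[C@](C)(C(C)=O)CC1
F2 | step 3 | {[(3R,4R)-3-(but-3-en-1-yl)-4-methyl-4-(prop-1-en-2-yl)cyclohex-1-en-1-yl]oxy}trimethylsilane | C[Si](C)(C)OC1=C[C@@H](CCC=C)[C@](C)(C(C)=C)CC1
F3 | step 3 | {[(4aR,8aR)-4a,5-dimethyl-3,4,4a,7,8,8a-hexahydronaphthalen-2-yl]oxy}trimethylsilane | C[Si](C)(C)OC1=C[C@H]2CCC=C(C)[C@]2(C)CC1
F4 | step 9 | methyl 2-[(1R,4aR,8aS)-1,4a,5-trimethyl-2-oxo-1,2,3,4,4a,7,8,8a-octahydronaphthalen-1-yl]acetate | COC(=O)C[C@@]1(C)C(=O)CC[C@@]2(C)C(C)=CCC[C@H]12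
F5 | step 9 | methyl 2-[(1R,4aR,8aR)-1,4a,5-trimethyl-2-methylidene-1,2,3,4,4a,7,8,8a-octahydronaphthalen-1-yl]acetate | COC(=O)C[C@@]1(C)C(=C)CC[C@@]2(C)C(C)=CCC[C@H]12
F6 | step 1 | 1-(1-methylcyclohexa-2,5-dien-1-yl)ethan-1-one | CC(=O)C1(C)C=CCC=C1
F7 | step 1 | 4-acetyl-4-methylcyclohexa-2,5-dien-1-one | CC(=O)C1(C)C=CC(=O)C=C1
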